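Labdane numbering: ring A = C1–C5 + C10, ring B = C5–C10, chain C11–C16 on C9, C17 on C8, C18/C19 on C4, C20 on C10. The enabling feature is the trans-fused A/B decalin, whose C4, C5, C10 and C9 centres adjoin the exocyclic C8=C17 alkene. An open chain with a C3–C4 epoxide, an E C5=C10 alkene and a C8=C9 allylsilane collapses to exactly this array from a chair–chair fold.
Retrosynthesis: C6=C7 goes back to a C7 alcohol and then to C7–H, the C18 acetate to a silyl ether, and C3–H to C3–OH. C4–C5 and C9–C10 are then cut together, which opens both rings. The chain is cut at C8–C17 and C7–C8 (a 1,1-dichloroalkene) and at the one-carbon junctions C6–C7 and C8–C9.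
Forward: an epoxy diene carrying C1–C7 (from geranyl acetate) and a dichloroalkene carrying C8–C16 (from methyl geranate) are joined at C7–C8. C17 with its silicon is then added at C8, ring A and then ring B close in one operation, and the periphery is adjusted (C3 deoxygenation, C18 acetate, C6=C7).
Stereochemistry: Sharpless epoxidation with D-(−)-diethyl tartrate is the only external source. C4 derives from it with inversion, and C5, C10 and C9 follow from the alkene geometries through the chair–chair fold. C3 is erased later and C7 is transient.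
Key step: step 11

Assumption: the target is read as the ent-labdane (4S,5S,9R,10S) with the acetoxymethyl group equatorial on C4 (C18). Commercial geranyl acetate and methyl geranate are taken as the pure E isomers.

Step 1
Reactants: 1 geranyl acetate [(2E)-3,7-dimethylocta-2,6-dien-1-yl acetate]
Product: 2 (2E,6E)-8-hydroxy-3,7-dimethylocta-2,6-dien-1-yl acetate
Conditions: SeO2 (cat.), t-BuOOH, salicylic acid (cat.), CH2Cl2, 0 °C to rt
Reagents that add atoms: tert-butyl hydroperoxide, CC(C)(C)OO (terminal oxygen source); selenium dioxide, O=[Se]=O (oxygen carrier)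
Why: The catalytic Riley oxidation (ene reaction, then [2,3]-shift) should attack the more electron-rich alkene remote from the acetate and hydroxylate only the methyl group trans to the chain, which fixes the E geometry that later places C18 equatorial.

Step 2
Reactants: 2 (2E,6E)-8-hydroxy-3,7-dimethylocta-2,6-dien-1-yl acetate
Product: 3 (2E)-5-[(2R,3R)-3-(hydroxymethyl)-3-methyloxiran-2-yl]-3-methylpent-2-en-1-yl acetate
Conditions: Ti(OiPr)4 (10 mol %), D-(−)-diethyl tartrate (12 mol %), t-BuOOH, 4 Å molecular sieves, CH2Cl2, −20 °C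
Reagents that add atoms: tert-butyl hydroperoxide, CC(C)(C)OO
Why: The Sharpless asymmetric epoxidation touches only the alkene of the free allylic alcohol, and the D-(−)-tartrate complex delivers oxygen to the face that gives the (R,R)-epoxide, which sets C3 and C4 of the labdane.

Step 3
Reactants: 3 (2E)-5-[(2R,3R)-3-(hydroxymethyl)-3-methyloxiran-2-yl]-3-methylpent-2-en-1-yl acetate
Product: 4 (2E)-5-[(2R,3R)-3-{[(tert-butyldiphenylsilyl)oxy]methyl}-3-methyloxiran-2-yl]-3-methylpent-2-en-1-yl acetate
Conditions: TBDPSCl, imidazole, CH2Cl2, 0 °C to rt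
Reagents that add atoms: tert-butyl(chloro)diphenylsilane, CC(C)(C)[Si](Cl)(c1ccccc1)c1ccccc1
Why: Imidazole-promoted silylation of the primary alcohol installs a bulky, non-participating ether that blocks Payne rearrangement and will tolerate the Lewis acid of the cyclization.

Step 4
Reactants: 4 (2E)-5-[(2R,3R)-3-{[(tert-butyldiphenylsilyl)oxy]methyl}-3-methyloxiran-2-yl]-3-methylpent-2-en-1-yl acetate
Product: 5 (2E)-5-[(2R,3R)-3-{[(tert-butyldiphenylsilyl)oxy]methyl}-3-methyloxiran-2-yl]-3-methylpent-2-en-1-ol
Conditions: K2CO3 (0.2 equiv), MeOH, 0 °C to rt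
Reagents that add atoms: none
Why: Carbonate-catalysed transesterification removes the acetate under conditions to which the epoxide and the tert-butyldiphenylsilyl ether are inert.

Step 5
Reactants: 5 (2E)-5-[(2R,3R)-3-{[(tert-butyldiphenylsilyl)oxy]methyl}-3-methyloxiran-2-yl]-3-methylpent-2-en-1-ol
Product: 6 (2E)-5-[(2R,3R)-3-{[(tert-butyldiphenylsilyl)oxy]methyl}-3-methyloxiran-2-yl]-3-methylpent-2-enal
Conditions: MnO2, CH2Cl2, rt
Reagents that add atoms: none
Why: The MnO2 oxidation is specific for allylic alcohols and proceeds under neutral conditions without E/Z isomerisation, so the enal should form with epoxide and alkene geometry intact.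

Step 6
Reactants: 6 (2E)-5-[(2R,3R)-3-{[(tert-butyldiphenylsilyl)oxy]methyl}-3-methyloxiran-2-yl]-3-methylpent-2-enal
Product: 7 tert-butyl({(2R,3R)-2-methyl-3-[(3E)-3-methylhexa-3,5-dien-1-yl]oxiran-2-yl}methoxy)diphenylsilane
Conditions: Ph3PCH3Br, n-BuLi, THF, −78 to 0 °C
Reagents that add atoms: methyltriphenylphosphonium bromide, C[P+](c1ccccc1)(c1ccccc1)c1ccccc1.[Br-]
Why: Wittig methylenation of the enal with the non-stabilised ylide adds C7 and, at low temperature, leaves the E C5=C10 alkene, the epoxide and the silyl ether untouched.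

Step 7
Reactants: 8 methyl geranate [methyl (2E)-3,7-dimethylocta-2,6-dienoate]
Product: 10 methyl (2E)-3-methyl-6-oxohex-2-enoate, via secondary ozonide 9 (not isolated)
Conditions: O3 (1 equiv, indicator-controlled), CH2Cl2, −78 °C; then Me2S, −78 °C to rt
Reagents that add atoms: ozone, [O-][O+]=O
Why: In this ozonolysis with reductive work-up the electrophilic ozone should cleave the electron-rich isopropylidene alkene far faster than the ester-conjugated one, which releases C9 as an aldehyde and keeps the E-enoate.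

Step 8
Reactants: 10 methyl (2E)-3-methyl-6-oxohex-2-enoate
Product: 11 methyl (2E)-7,7-dichloro-3-methylhepta-2,6-dienoate
Conditions: PPh3, BrCCl3, CH2Cl2, 0 °C to rt
Reagents that add atoms: bromotrichloromethane, ClC(Cl)(Cl)Br
Why: The Ramirez-type gem-dichloroolefination (Wittig reaction of Ph3P=CCl2 made in situ) adds C8 as a dihalide handle under neutral conditions that spare the enoate.

Step 9
Reactants: 7 tert-butyl({(2R,3R)-2-methyl-3-[(3E)-3-methylhexa-3,5-dien-1-yl]oxiran-2-yl}methoxy)diphenylsilane; 11 methyl (2E)-7,7-dichloro-3-methylhepta-2,6-dienoate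
Product: 13 methyl (2E,6Z,10E,14R,15R)-16-[(tert-butyldiphenylsilyl)oxy]-7-chloro-14,15-epoxy-3,11,15-trimethylhexadeca-2,6,10-trienoate, via B-alkyl-9-BBN adduct 12 (not isolated)
Conditions: 7, 9-BBN, THF, 0 °C to rt; then 11, Pd2(dba)3 (2.5 mol %), Xantphos (5 mol %), aq. K3PO4, THF, 60 °C
Reagents that add atoms: none
Why: 9-BBN adds to the unhindered terminal CH2 of the diene with boron on C7, and in the B-alkyl Suzuki–Miyaura coupling zerovalent palladium carrying the wide-bite-angle ligand inserts only into the C–Cl bond trans to the C11 chain, so a single substitution should give the Z-chloroalkene with C7 trans to C11.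

Step 10
Reactants: 13 methyl (2E,6Z,10E,14R,15R)-16-[(tert-butyldiphenylsilyl)oxy]-7-chloro-14,15-epoxy-3,11,15-trimethylhexadeca-2,6,10-trienoate
Product: 14 methyl (2E,6Z,10E,14R,15R)-16-[(tert-butyldiphenylsilyl)oxy]-14,15-epoxy-3,11,15-trimethyl-7-[(trimethylsilyl)methyl]hexadeca-2,6,10-trienoate
Conditions: Me3SiCH2MgCl, ZnCl2, THF, 0 °C; then 13, Pd(PtBu3)2 (5 mol %), THF/NMP, 45 °C
Reagents that add atoms: (trimethylsilyl)methylmagnesium chloride, C[Si](C)(C)C[Mg]Cl
Why: Negishi coupling at the remaining C–Cl bond, enabled by the bulky electron-rich phosphine, proceeds with retention and puts CH2SiMe3 cis to C11, while the mild zinc reagent has no β-hydrogen and leaves ester, epoxide and silyl ether alone.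

Step 11
Reactants: 14 methyl (2E,6Z,10E,14R,15R)-16-[(tert-butyldiphenylsilyl)oxy]-14,15-epoxy-3,11,15-trimethyl-7-[(trimethylsilyl)methyl]hexadeca-2,6,10-trienoate
Product: 15 methyl ent-3β-hydroxy-18-[(tert-butyldiphenylsilyl)oxy]labda-8(17),13E-dien-15-oate [(3R,4S,5S,9R,10S); trans-decalin; 3-OH, C18 and the C9 chain equatorial; C19 and C20 axial on one face]
Conditions: MeAlCl2 (3 equiv), CH2Cl2 (0.01 M), −78 °C; aqueous quench
Reagents that add atoms: none
Why: MeAlCl2 binds the epoxide oxygen (the ester takes up a further equivalent), the C4–O bond stretches at the tertiary carbon, the C5=C10 π bond attacks C4 from the rear, C9 of the allylsilane captures the developing C10 cation, and the β-silyl-stabilised C8 cation sheds Me3SiCl so that the alkene can only end up as C8=C17. The closest known reaction type is the Lewis-acid-promoted, epoxide-initiated cation–olefin bicyclization with an allylsilane terminator, established for 3-hydroxy-8(17)-methylene trans-decalins, also with an oxygenated carbon on C4. Ring A (C4–C5) closes 6-endo with respect to both the epoxide and the C5=C10 alkene, and ring B (C9–C10) closes 6-endo-trig, each through a chair. C3 keeps its Sharpless configuration with its oxygen equatorial, C4 is inverted so that the CH2OSi group (trans to the chain on the epoxide) becomes equatorial C18 and the methyl group axial C19, antiperiplanar addition across the E C5=C10 alkene sets H5 and C20 trans-diaxial, and the C7/C11-trans geometry of C8=C9 places C11 equatorial at C9, the absolute sense of C5, C10 and C9 being dictated by the one chair–chair fold open to the (3R,4R)-epoxide. The step needs opening at C4 rather than C3, a silent C13=C14 alkene, no participation from C18 and a single alkene regioisomer, which are secured in turn by tertiary versus secondary cation character, the electron-poor aluminium-complexed enoate, the bulky non-nucleophilic silyl ether and silicon-directed termination. MeAlCl2 also destroys adventitious HCl as methane, which protects the allylsilane from protodesilylation.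

Step 12
Reactants: 15 methyl ent-3β-hydroxy-18-[(tert-butyldiphenylsilyl)oxy]labda-8(17),13E-dien-15-oate
Product: 16 methyl ent-3β-[(1H-imidazol-1-ylcarbonothioyl)oxy]-18-[(tert-butyldiphenylsilyl)oxy]labda-8(17),13E-dien-15-oate
Conditions: 1,1'-thiocarbonyldiimidazole, DMAP (cat.), 1,2-dichloroethane, 80 °C
Reagents that add atoms: 1,1'-thiocarbonyldiimidazole, S=C(n1ccnc1)n1ccnc1
Why: Thioacyl transfer under neutral DMAP catalysis (first half of the Barton–McCombie deoxygenation) derivatises the hindered equatorial C3 alcohol without the strong base that could make the C18 silyl group migrate.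

Step 13
Reactants: 16 methyl ent-3β-[(1H-imidazol-1-ylcarbonothioyl)oxy]-18-[(tert-butyldiphenylsilyl)oxy]labda-8(17),13E-dien-15-oate
Product: 17 methyl ent-18-[(tert-butyldiphenylsilyl)oxy]labda-8(17),13E-dien-15-oate
Conditions: Bu3SnH, AIBN (cat.), toluene, 100 °C
Reagents that add atoms: none
Why: In the Barton–McCombie chain the tin radical adds to C=S, the C3–O bond fragments to a secondary radical held in rigid ring A out of reach of both alkenes, and hydrogen transfer from the stannane leaves CH2 at C3.

Step 14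
Reactants: 17 methyl ent-18-[(tert-butyldiphenylsilyl)oxy]labda-8(17),13E-dien-15-oate
Product: 18 methyl ent-18-hydroxylabda-8(17),13E-dien-15-oate
Conditions: TBAF, THF, rt to 45 °C
Reagents that add atoms: none
Why: Fluoride-induced desilylation, driven by the strong Si–F bond, frees the neopentyl C18 alcohol without affecting the methyl ester or either alkene.

Step 15
Reactants: 18 methyl ent-18-hydroxylabda-8(17),13E-dien-15-oate
Product: 19 methyl ent-18-acetoxylabda-8(17),13E-dien-15-oate
Conditions: Ac2O, pyridine, DMAP (cat.), CH2Cl2, rt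
Reagents that add atoms: acetic anhydride, CC(=O)OC(C)=O
Why: DMAP-catalysed acylation readily acetylates the only hydroxyl group present, even at a neopentyl position.

Step 16
Reactants: 19 methyl ent-18-acetoxylabda-8(17),13E-dien-15-oate
Product: 20 methyl ent-18-acetoxy-7α-hydroxylabda-8(17),13E-dien-15-oate (axial 7-OH on the face of H5 and H9, opposite to C20)
Conditions: SeO2 (cat.), t-BuOOH, CH2Cl2, 0 °C to rt
Reagents that add atoms: tert-butyl hydroperoxide, CC(C)(C)OO (terminal oxygen source); selenium dioxide, O=[Se]=O (oxygen carrier)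
Why: In this Riley allylic oxidation SeO2 engages the electron-rich C8=C17 alkene rather than the enoate in an ene reaction from the face opposite axial C20, takes the axial hydrogen on C7 rather than the shielded tertiary hydrogen on C9, and the [2,3]-shift restores the exocyclic alkene with an axial C7 hydroxyl.

Step 17
Reactants: 20 methyl ent-18-acetoxy-7α-hydroxylabda-8(17),13E-dien-15-oate
Product: 21 methyl ent-18-acetoxylabda-6,8(17),13E-trien-15-oate [(4S,5S,9R,10S); CNP0148290.1]
Conditions: Martin sulfurane Ph2S[OC(CF3)2Ph]2, CH2Cl2, 0 °C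
Reagents that add atoms: none
Why: In the Martin sulfurane dehydration the alkoxysulfonium group on axial C7–O lies antiperiplanar to the axial hydrogen on C6, the only carbon next to C7 that carries hydrogen, so a non-acidic E2 elimination should give C6=C7 in conjugation with C8=C17.

Compound list
1 | geranyl acetate | CC(C)=CCC/C(C)=C/COC(C)=O | starting material
2 | (2E,6E)-8-hydroxy-3,7-dimethylocta-2,6-dien-1-yl acetate | OC/C(C)=C/CC/C(C)=C/COC(C)=O | intermediate
3 | (2E)-5-[(2R,3R)-3-(hydroxymethyl)-3-methyloxiran-2-yl]-3-methylpent-2-en-1-yl acetate | OC[C@@]1(C)O[C@@H]1CC/C(C)=C/COC(C)=O | intermediate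
4 | (2E)-5-[(2R,3R)-3-{[(tert-butyldiphenylsilyl)oxy]methyl}-3-methyloxiran-2-yl]-3-methylpent-2-en-1-yl acetate | CC(C)(C)[Si](c1ccccc1)(c1ccccc1)OC[C@@]1(C)O[C@@H]1CC/C(C)=C/COC(C)=O | intermediate
5 | (2E)-5-[(2R,3R)-3-{[(tert-butyldiphenylsilyl)oxy]methyl}-3-methyloxiran-2-yl]-3-methylpent-2-en-1-ol | CC(C)(C)[Si](c1ccccc1)(c1ccccc1)OC[C@@]1(C)O[C@@H]1CC/C(C)=C/CO | intermediate
6 | (2E)-5-[(2R,3R)-3-{[(tert-butyldiphenylsilyl)oxy]methyl}-3-methyloxiran-2-yl]-3-methylpent-2-enal | CC(C)(C)[Si](c1ccccc1)(c1ccccc1)OC[C@@]1(C)O[C@@H]1CC/C(C)=C/C=O | intermediate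
7 | tert-butyl({(2R,3R)-2-methyl-3-[(3E)-3-methylhexa-3,5-dien-1-yl]oxiran-2-yl}methoxy)diphenylsilane | CC(C)(C)[Si](c1ccccc1)(c1ccccc1)OC[C@@]1(C)O[C@@H]1CC/C(C)=C/C=C | intermediate
8 | methyl geranate | CC(C)=CCC/C(C)=C/C(=O)OC | starting material
9 | methyl (2E)-5-(5,5-dimethyl-1,2,4-trioxolan-3-yl)-3-methylpent-2-enoate (secondary ozonide, not isolated) | CC1(C)OOC(CC/C(C)=C/C(=O)OC)O1 | intermediate
10 | methyl (2E)-3-methyl-6-oxohex-2-enoate | O=CCC/C(C)=C/C(=O)OC | intermediate
11 | methyl (2E)-7,7-dichloro-3-methylhepta-2,6-dienoate | ClC(Cl)=CCC/C(C)=C/C(=O)OC | intermediate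
12 | 9-{(3E)-6-[(2R,3R)-3-{[(tert-butyldiphenylsilyl)oxy]methyl}-3-methyloxiran-2-yl]-4-methylhex-3-en-1-yl}-9-borabicyclo[3.3.1]nonane (not isolated) | CC(C)(C)[Si](c1ccccc1)(c1ccccc1)OC[C@@]1(C)O[C@@H]1CC/C(C)=C/CCB1C2CCCC1CCC2 | intermediate
13 | methyl (2E,6Z,10E,14R,15R)-16-[(tert-butyldiphenylsilyl)oxy]-7-chloro-14,15-epoxy-3,11,15-trimethylhexadeca-2,6,10-trienoate | CC(C)(C)[Si](c1ccccc1)(c1ccccc1)OC[C@@]1(C)O[C@@H]1CC/C(C)=C/CC/C(Cl)=C/CC/C(C)=C/C(=O)OC | intermediate
14 | methyl (2E,6Z,10E,14R,15R)-16-[(tert-butyldiphenylsilyl)oxy]-14,15-epoxy-3,11,15-trimethyl-7-[(trimethylsilyl)methyl]hexadeca-2,6,10-trienoate | CC(C)(C)[Si](c1ccccc1)(c1ccccc1)OC[C@@]1(C)O[C@@H]1CC/C(C)=C/CC/C(C[Si](C)(C)C)=C/CC/C(C)=C/C(=O)OC | intermediate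
15 | methyl ent-3β-hydroxy-18-[(tert-butyldiphenylsilyl)oxy]labda-8(17),13E-dien-15-oate | C=C1CC[C@@H]2[C@@](C)(CO[Si](c3ccccc3)(c3ccccc3)C(C)(C)C)[C@H](O)CC[C@@]2(C)[C@@H]1CC/C(C)=C/C(=O)OC | intermediate
16 | methyl ent-3β-[(1H-imidazol-1-ylcarbonothioyl)oxy]-18-[(tert-butyldiphenylsilyl)oxy]labda-8(17),13E-dien-15-oate | C=C1CC[C@@H]2[C@@](C)(CO[Si](c3ccccc3)(c3ccccc3)C(C)(C)C)[C@H](OC(=S)n3ccnc3)CC[C@@]2(C)[C@@H]1CC/C(C)=C/C(=O)OC | intermediate
17 | methyl ent-18-[(tert-butyldiphenylsilyl)oxy]labda-8(17),13E-dien-15-oate | C=C1CC[C@@H]2[C@@](C)(CO[Si](c3ccccc3)(c3ccccc3)C(C)(C)C)CCC[C@@]2(C)[C@@H]1CC/C(C)=C/C(=O)OC | intermediate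
18 | methyl ent-18-hydroxylabda-8(17),13E-dien-15-oate | C=C1CC[C@@H]2[C@@](C)(CO)CCC[C@@]2(C)[C@@H]1CC/C(C)=C/C(=O)OC | intermediate
19 | methyl ent-18-acetoxylabda-8(17),13E-dien-15-oate | C=C1CC[C@@H]2[C@@](C)(COC(C)=O)CCC[C@@]2(C)[C@@H]1CC/C(C)=C/C(=O)OC | intermediate
20 | methyl ent-18-acetoxy-7α-hydroxylabda-8(17),13E-dien-15-oate | C=C1[C@@H](O)C[C@@H]2[C@@](C)(COC(C)=O)CCC[C@@]2(C)[C@@H]1CC/C(C)=C/C(=O)OC | intermediate
21 | methyl ent-18-acetoxylabda-6,8(17),13E-trien-15-oate (CNP0148290.1) | C=C1C=C[C@@H]2[C@@](C)(COC(C)=O)CCC[C@@]2(C)[C@@H]1CC/C(C)=C/C(=O)OC | target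

Total step count: 17. Longest linear sequence: 15 steps (steps 1–6 and 9–17, from geranyl acetate).

Steps most likely to fail

1. Step 11 (key step).
- What may go wrong: the C18 oxygen slows ionisation at C4 and the ester demands excess Lewis acid. Protodesilylation of the allylsilane, or proton loss after ring A has closed, may therefore outrun the attack of C9 on C10.
- Fallback: it sets out from chloride 13 and comes back at 15. The chloroalkene of 13 is itself used as a silicon-free, masked-ketone terminator in a chloroalkene-terminated cation–olefin cyclization. MeAlCl2 in CH2Cl2 closes the same C4–C5 and C9–C10 bonds, and the α-chloro cation at C8 is hydrolysed on aqueous work-up. The product should be methyl ent-3β-hydroxy-8-oxo-18-[(tert-butyldiphenylsilyl)oxy]-17-norlabd-13E-en-15-oate F1, in which the C9 chain holds the more stable equatorial position. Wittig methylenation of the C8 ketone (Ph3P=CH2, THF) then brings in C17 and gives 15.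

2. Step 10.
- What may go wrong: oxidative addition into the hindered alkenyl chloride may be slow. It could then force temperatures at which zinc salts open the epoxide or the alkene geometry erodes.
- Fallback: it sets out from 7 and 10 and comes back at 14, replacing the chloride and borane pair by a bromide and organozinc pair.
  - Borane 12 made from 7 is oxidised (NaBO3, THF/H2O) to (3E)-6-[(2R,3R)-3-{[(tert-butyldiphenylsilyl)oxy]methyl}-3-methyloxiran-2-yl]-4-methylhex-3-en-1-ol F2.
  - I2, PPh3 and imidazole convert this alcohol into tert-butyl({(2R,3R)-3-[(3E)-6-iodo-3-methylhex-3-en-1-yl]-2-methyloxiran-2-yl}methoxy)diphenylsilane F3.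
  - LiCl-assisted zinc insertion then gives the corresponding alkylzinc iodide F4.
  - Aldehyde 10 is turned with CBr4 and PPh3 into methyl (2E)-7,7-dibromo-3-methylhepta-2,6-dienoate F5.
  - Trans-selective Negishi monoalkylation of F5 with F4, using PdCl2(DPEphos), should give methyl (2E,6Z,10E,14R,15R)-7-bromo-16-[(tert-butyldiphenylsilyl)oxy]-14,15-epoxy-3,11,15-trimethylhexadeca-2,6,10-trienoate F6.
  - The weaker C–Br bond of F6 should accept Me3SiCH2ZnCl with Pd(PtBu3)2 at room temperature to give 14.

3. Step 17.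
- What may go wrong: the activated allylic alcohol may ionise and be captured at C17 (allylic transposition). Alternatively the diene may drift into ring B instead of forming by clean elimination toward C6.
- Fallback: it sets out from 20 and comes back at 21. Methyl chloroformate and pyridine give methyl ent-18-acetoxy-7α-[(methoxycarbonyl)oxy]labda-8(17),13E-dien-15-oate F7. Catalytic Pd(PPh3)4 in refluxing THF then effects the palladium-catalysed elimination of an allylic carbonate. Zerovalent palladium ionises the carbonate anti to give the π-allyl complex spanning C7–C8–C17. The only β-hydrogens available to this complex sit on C6, so syn β-hydride loss should deliver 21 under neutral conditions.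

Further compounds
F1 | step 11 | methyl ent-3β-hydroxy-8-oxo-18-[(tert-butyldiphenylsilyl)oxy]-17-norlabd-13E-en-15-oate | O=C1CC[C@@H]2[C@@](C)(CO[Si](c3ccccc3)(c3ccccc3)C(C)(C)C)[C@H](O)CC[C@@]2(C)[C@@H]1CC/C(C)=C/C(=O)OC
F2 | step 10 | (3E)-6-[(2R,3R)-3-{[(tert-butyldiphenylsilyl)oxy]methyl}-3-methyloxiran-2-yl]-4-methylhex-3-en-1-ol | CC(C)(C)[Si](c1ccccc1)(c1ccccc1)OC[C@@]1(C)O[C@@H]1CC/C(C)=C/CCO
F3 | step 10 | tert-butyl({(2R,3R)-3-[(3E)-6-iodo-3-methylhex-3-en-1-yl]-2-methyloxiran-2-yl}methoxy)diphenylsilane | CC(C)(C)[Si](c1ccccc1)(c1ccccc1)OC[C@@]1(C)O[C@@H]1CC/C(C)=C/CCI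
F4 | step 10 | {(3E)-6-[(2R,3R)-3-{[(tert-butyldiphenylsilyl)oxy]methyl}-3-methyloxiran-2-yl]-4-methylhex-3-en-1-yl}zinc iodide | CC(C)(C)[Si](c1ccccc1)(c1ccccc1)OC[C@@]1(C)O[C@@H]1CC/C(C)=C/CC[Zn]I
F5 | step 10 | methyl (2E)-7,7-dibromo-3-methylhepta-2,6-dienoate | BrC(Br)=CCC/C(C)=C/C(=O)OC
F6 | step 10 | methyl (2E,6Z,10E,14R,15R)-7-bromo-16-[(tert-butyldiphenylsilyl)oxy]-14,15-epoxy-3,11,15-trimethylhexadeca-2,6,10-trienoate | CC(C)(C)[Si](c1ccccc1)(c1ccccc1)OC[C@@]1(C)O[C@@H]1CC/C(C)=C/CC/C(Br)=C/CC/C(C)=C/C(=O)OC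
F7 | step 17 | methyl ent-18-acetoxy-7α-[(methoxycarbonyl)oxy]labda-8(17),13E-dien-15-oate | C=C1[C@@H](OC(=O)OC)C[C@@H]2[C@@](C)(COC(C)=O)CCC[C@@]2(C)[C@@H]1CC/C(C)=C/C(=O)OC
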